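Ring C is a quinone in which C1(=O), C2(OAr), C3(Me) and C4(=O) lie in a row and C5(H)=C6(iPr) closes the ring. The four-carbon row is the skeleton of a 3-aryloxy-4-methylcyclobutenedione, and the C5=C6 pair is a 3-methylbut-1-en-2-yl unit.
Cuts, in order: quinone to hydroquinone; C4–C5 (6π closure, with the C1–C4 bond of a cyclobutenone restored); C1–C6 (alkenyllithium + carbonyl); O–C2 (phenoxide + vinylogous acid chloride); ring A C1–O of the diaryl ether (Ullmann).
Forward: carvacrol gives one aryl iodide. It is ring A as it stands, and it becomes ring B after I→OH exchange, MOM protection and directed ortho-hydroxylation. Copper then joins the two to A–O–B.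
The freed ring B phenol is attached to the four-membered ring made from dimethyl squarate. The Shapiro alkenyllithium from 3-methylbutan-2-one is added, heating builds ring C (the only ring formed in the route), and Ag2O finishes.
Stereochemistry: the target has no stereocentre. The single carbinol centre met on the way is racemic and disappears when the four-membered ring opens.

Key step: step 14

Assumption: the SMILES carries no stereodescriptor and the diaryl ether axes should rotate freely, so the compound is treated as achiral and "single enantiomer" adds no requirement.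

Step 1
Reactants: 1 carvacrol (5-isopropyl-2-methylphenol)
Product: 2 carvacrol methyl ether (5-isopropyl-2-methylanisole)
Conditions: MeI, K2CO3, acetone, reflux
Reagents that add atoms: methyl iodide, CI
Why: Williamson ether synthesis installs the methoxy group that rings A and B both keep, before any second oxygen is present.

Step 2
Reactants: 2 carvacrol methyl ether
Product: 3 1-iodo-2-isopropyl-4-methoxy-5-methylbenzene
Conditions: NIS, TFA (cat.), MeCN, rt, dark
Reagents that add atoms: N-iodosuccinimide, O=C1CCC(=O)N1I
Why: Electrophilic aromatic iodination with acid-activated NIS should go para to the methoxy group, because the only free ortho site is wedged between OMe and isopropyl.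

Step 3
Reactants: 3 1-iodo-2-isopropyl-4-methoxy-5-methylbenzene
Product: 6 2-isopropyl-4-methoxy-5-methylphenol, via aryllithium 4 (not isolated), via lithium aryl(trimethoxy)borate 5 (not isolated)
Conditions: n-BuLi, THF, −78 °C; B(OMe)3, −78 °C → rt; 30% H2O2, aq NaOH, 0 °C → rt
Reagents that add atoms: hydrogen peroxide, OO (phenol oxygen); n-butyllithium, [Li]CCCC (lithium of 4 and 5 only); trimethyl borate, COB(OC)OC (boron and methoxy groups of 5 only)
Why: Iodine–lithium exchange, borylation and alkaline peroxide oxidation (1,2-aryl shift from boron to oxygen) replace iodine by hydroxyl at the same carbon, so the regiochemistry of step 2 is carried over.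

Step 4
Reactants: 6 2-isopropyl-4-methoxy-5-methylphenol
Product: 7 1-isopropyl-5-methoxy-2-(methoxymethoxy)-4-methylbenzene (MOM ether of 6)
Conditions: MOMCl, iPr2NEt, CH2Cl2, 0 °C → rt
Reagents that add atoms: chloromethyl methyl ether, COCCl
Why: Standard acetal protection of a phenol gives a small group that withstands base and organolithiums and also directs the next metalation.

Step 5
Reactants: 7 MOM ether of 6
Product: 10 3-isopropyl-5-methoxy-2-(methoxymethoxy)-6-methylphenol, via ortho-lithiated MOM ether 8 (not isolated), via lithium aryl(trimethoxy)borate 9 (not isolated)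
Conditions: n-BuLi, TMEDA, Et2O, 0 °C → rt; B(OMe)3, −78 °C → rt; 30% H2O2, aq NaOH, 0 °C
Reagents that add atoms: hydrogen peroxide, OO (phenol oxygen); n-butyllithium, [Li]CCCC (lithium of 8 and 9 only); trimethyl borate, COB(OC)OC (boron and methoxy groups of 9 only)
Why: In this directed ortho metalation the chelating OMOM group outranks OMe as a director and has one free ortho position only (between OMOM and methyl), and borylation–oxidation turns the C–Li bond into C–OH.

Step 6
Reactants: 10 3-isopropyl-5-methoxy-2-(methoxymethoxy)-6-methylphenol; 3 1-iodo-2-isopropyl-4-methoxy-5-methylbenzene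
Product: 11 1-isopropyl-3-(2-isopropyl-4-methoxy-5-methylphenoxy)-5-methoxy-2-(methoxymethoxy)-4-methylbenzene (MOM-protected A–O–B ether)
Conditions: CuI (20 mol %), picolinic acid (40 mol %), K3PO4, DMSO, 105 °C, Ar; 3 in excess (1.5 equiv)
Reagents that add atoms: none
Why: This ligand-assisted Ullmann diaryl ether synthesis uses the doubly ortho-substituted ring as the phenoxide and gives the halide only one ortho group, which is the pairing copper/picolinate catalysis tolerates best.

Step 7
Reactants: 11 MOM-protected A–O–B ether
Product: 12 6-isopropyl-2-(2-isopropyl-4-methoxy-5-methylphenoxy)-4-methoxy-3-methylphenol (written ArOH from here on; ArO– is its aryloxy residue)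
Conditions: conc. HCl (cat.), MeOH, 50 °C
Reagents that add atoms: none
Why: Acid-catalysed acetal exchange removes the MOM group, while aryl methyl ethers and the diaryl ether are inert to dilute methanolic acid.

Step 8
Reactants: 13 dimethyl squarate
Product: 15 3-methoxy-4-methylcyclobut-3-ene-1,2-dione, via carbinol adduct 14 (not isolated)
Conditions: MeLi, THF, −78 °C; aq NH4Cl; crude 14, conc. HCl (cat.), CH2Cl2, rt
Reagents that add atoms: methyllithium, [Li]C
Why: 1,2-Addition of an organolithium to one squarate carbonyl, then acid-promoted allylic transposition with loss of methanol, is the standard entry to 3-alkoxy-4-alkylcyclobutenediones.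

Step 9
Reactants: 15 3-methoxy-4-methylcyclobut-3-ene-1,2-dione
Product: 16 3-hydroxy-4-methylcyclobut-3-ene-1,2-dione
Conditions: 2 M HCl, THF, reflux; evaporation, azeotropic drying (toluene)
Reagents that add atoms: water, O
Why: Acid hydrolysis of the vinylogous ester (addition–elimination of water) should give the strongly acidic semisquaric acid, which is isolated simply by evaporation.

Step 10
Reactants: 16 3-hydroxy-4-methylcyclobut-3-ene-1,2-dione
Product: 17 3-chloro-4-methylcyclobut-3-ene-1,2-dione
Conditions: (COCl)2, DMF (cat.), CH2Cl2, 0 °C → reflux; concentrated and used at once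
Reagents that add atoms: oxalyl chloride, O=C(Cl)C(=O)Cl
Why: Vilsmeier-type activation converts the vinylogous carboxylic acid into its vinylogous acid chloride, just as a carboxylic acid gives an acyl chloride.

Step 11
Reactants: 12 ArOH; 17 3-chloro-4-methylcyclobut-3-ene-1,2-dione
Product: 19 3-(ArO)-4-methylcyclobut-3-ene-1,2-dione, via sodium phenoxide 18 (not isolated)
Conditions: NaH, THF, 0 °C; cannulated into 17 (1.2 equiv), THF, −78 → 0 °C
Reagents that add atoms: sodium hydride, [H-].[Na+] (sodium of 18 only)
Why: Addition–elimination at the chlorine-bearing sp2 carbon of a flat, strongly electrophilic ring behaves like an O-acylation, so even a phenoxide flanked by isopropyl and aryloxy should reach it, and inverse addition keeps free phenoxide away from the product.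

Step 12
Reactants: 20 3-methylbutan-2-one
Product: 21 (E)-3-methylbutan-2-one 2,4,6-triisopropylbenzenesulfonylhydrazone
Conditions: TrisNHNH2, MeOH, HCl (cat.), rt; crystallisation
Reagents that add atoms: 2,4,6-triisopropylbenzenesulfonohydrazide, CC(C)c1cc(C(C)C)c(S(=O)(=O)NN)c(C(C)C)c1
Why: Acid-catalysed condensation of a ketone with a sulfonyl hydrazide should give the crystalline E-hydrazone, whose sulfonamide nitrogen sits on the methyl side.

Step 13
Reactants: 21 trisylhydrazone; 19 3-(ArO)-4-methylcyclobut-3-ene-1,2-dione
Product: 23 (±)-3-(ArO)-4-hydroxy-2-methyl-4-(3-methylbut-1-en-2-yl)cyclobut-2-en-1-one, via 3-methylbut-1-en-2-yllithium 22 (not isolated)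
Conditions: 21 (1.2 equiv), n-BuLi (2.35 equiv), THF, −78 → 0 °C until N2 ceases, recooled to −78 °C; cannulated into 19, THF, −78 °C; sat. NH4Cl at −78 °C; short Et3N-deactivated silica plug
Reagents that add atoms: n-butyllithium, [Li]CCCC (lithium of 22 only)
Why: The Shapiro reaction (syn-directed kinetic deprotonation at the methyl group, then loss of sulfinate and N2) delivers the 1,1-disubstituted alkenyllithium, which adds 1,2 to the carbonyl beside C–OAr because the other carbonyl is deactivated as a vinylogous ester, and the new carbinol centre forms racemic and needs no control.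

Step 14
Reactants: 23 (±)-3-(ArO)-4-hydroxy-2-methyl-4-(3-methylbut-1-en-2-yl)cyclobut-2-en-1-one
Product: 26 2-(ArO)-6-isopropyl-3-methylbenzene-1,4-diol, via dienylketene 24 (not isolated), via cyclohexadienone 25 (not isolated)
Conditions: toluene (0.01 M, degassed), reflux, Ar
Reagents that add atoms: none
Why: Heat cleaves the bond between C=O and C–OH of the cyclobutenone in a conrotatory 4π electrocyclic opening, and because the donor hydroxyl turns outward the alkenyl group ends up cis to the ketene terminus in 24. A thermal disrotatory 6π electrocyclisation then bonds the ketene carbon (future C4) to the terminal =CH2 (future C5), closing six-membered ring C as dienone 25, and enolisation gives aromatic 26. The closest known reaction type is the thermal ring expansion of 4-alkenyl-4-hydroxycyclobutenones to hydroquinones, the alkenyl relative of the Moore rearrangement. No stereocentre is created, and the racemic carbinol carbon becomes the sp2 carbon C1. The step needs only positional selectivity and torquoselectivity: the positions are fixed by the substitution of 23 (OAr beside the carbinol, methyl beside the carbonyl, isopropyl on the inner alkene carbon), and outward rotation of OH secures the geometry that can close. High dilution and exclusion of oxygen should suppress ketene dimerisation and premature oxidation.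

Step 15
Reactants: 26 2-(ArO)-6-isopropyl-3-methylbenzene-1,4-diol
Product: 27 2-(ArO)-6-isopropyl-3-methylcyclohexa-2,5-diene-1,4-dione (target, CNP0335608.0)
Conditions: Ag2O, Na2SO4, Et2O, rt
Reagents that add atoms: none
Why: Silver(I) oxide dehydrogenates the free hydroquinone under neutral conditions, whereas rings A and B carry only etherified oxygens and stay untouched (cerium(IV) is avoided for that reason).

Compound list
1 | carvacrol (5-isopropyl-2-methylphenol) | Cc1ccc(C(C)C)cc1O | starting material
2 | carvacrol methyl ether | COc1cc(C(C)C)ccc1C | intermediate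
3 | 1-iodo-2-isopropyl-4-methoxy-5-methylbenzene | COc1cc(C(C)C)c(I)cc1C | intermediate
4 | (2-isopropyl-4-methoxy-5-methylphenyl)lithium | [Li]c1cc(C)c(OC)cc1C(C)C | intermediate
5 | lithium (2-isopropyl-4-methoxy-5-methylphenyl)trimethoxyborate | [Li+].COc1cc(C(C)C)c([B-](OC)(OC)OC)cc1C | intermediate
6 | 2-isopropyl-4-methoxy-5-methylphenol | COc1cc(C(C)C)c(O)cc1C | intermediate
7 | 1-isopropyl-5-methoxy-2-(methoxymethoxy)-4-methylbenzene | COCOc1cc(C)c(OC)cc1C(C)C | intermediate
8 | [3-isopropyl-5-methoxy-2-(methoxymethoxy)-6-methylphenyl]lithium | COCOc1c([Li])c(C)c(OC)cc1C(C)C | intermediate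
9 | lithium [3-isopropyl-5-methoxy-2-(methoxymethoxy)-6-methylphenyl]trimethoxyborate | [Li+].COCOc1c([B-](OC)(OC)OC)c(C)c(OC)cc1C(C)C | intermediate
10 | 3-isopropyl-5-methoxy-2-(methoxymethoxy)-6-methylphenol | COCOc1c(O)c(C)c(OC)cc1C(C)C | intermediate
11 | MOM-protected A–O–B diaryl ether | COCOc1c(Oc2cc(C)c(OC)cc2C(C)C)c(C)c(OC)cc1C(C)C | intermediate
12 | 6-isopropyl-2-(2-isopropyl-4-methoxy-5-methylphenoxy)-4-methoxy-3-methylphenol (ArOH) | COc1cc(C(C)C)c(Oc2c(C)c(OC)cc(C(C)C)c2O)cc1C | intermediate
13 | dimethyl squarate | COC1=C(OC)C(=O)C1=O | starting material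
14 | (±)-4-hydroxy-2,3-dimethoxy-4-methylcyclobut-2-en-1-one | COC1=C(OC)C(C)(O)C1=O | intermediate
15 | 3-methoxy-4-methylcyclobut-3-ene-1,2-dione | COC1=C(C)C(=O)C1=O | intermediate
16 | 3-hydroxy-4-methylcyclobut-3-ene-1,2-dione | CC1=C(O)C(=O)C1=O | intermediate
17 | 3-chloro-4-methylcyclobut-3-ene-1,2-dione | CC1=C(Cl)C(=O)C1=O | intermediate
18 | sodium salt of 12 | [Na+].COc1cc(C(C)C)c(Oc2c(C)c(OC)cc(C(C)C)c2[O-])cc1C | intermediate
19 | 3-(ArO)-4-methylcyclobut-3-ene-1,2-dione | COc1cc(C(C)C)c(Oc2c(C)c(OC)cc(C(C)C)c2OC2=C(C)C(=O)C2=O)cc1C | intermediate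
20 | 3-methylbutan-2-one | CC(C)C(C)=O | starting material
21 | (E)-3-methylbutan-2-one 2,4,6-triisopropylbenzenesulfonylhydrazone | CC(C)/C(C)=N/NS(=O)(=O)c1c(C(C)C)cc(C(C)C)cc1C(C)C | intermediate
22 | 3-methylbut-1-en-2-yllithium | [Li]C(=C)C(C)C | intermediate
23 | (±)-3-(ArO)-4-hydroxy-2-methyl-4-(3-methylbut-1-en-2-yl)cyclobut-2-en-1-one | COc1cc(C(C)C)c(Oc2c(C)c(OC)cc(C(C)C)c2OC2=C(C)C(=O)C2(O)C(=C)C(C)C)cc1C | intermediate
24 | (3Z)-3-(ArO)-4-hydroxy-2,6-dimethyl-5-methylidenehepta-1,3-dien-1-one (dienylketene) | COc1cc(C(C)C)c(Oc2c(C)c(OC)cc(C(C)C)c2O/C(C(C)=C=O)=C(\O)C(=C)C(C)C)cc1C | intermediate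
25 | 3-(ArO)-4-hydroxy-5-isopropyl-2-methylcyclohexa-2,4-dien-1-one | COc1cc(C(C)C)c(Oc2c(C)c(OC)cc(C(C)C)c2OC2=C(C)C(=O)CC(C(C)C)=C2O)cc1C | intermediate
26 | 2-(ArO)-6-isopropyl-3-methylbenzene-1,4-diol | COc1cc(C(C)C)c(Oc2c(C)c(OC)cc(C(C)C)c2Oc2c(C)c(O)cc(C(C)C)c2O)cc1C | intermediate
27 | 2-(ArO)-6-isopropyl-3-methylcyclohexa-2,5-diene-1,4-dione | COc1cc(C(C)C)c(Oc2c(C)c(OC)cc(C(C)C)c2OC2=C(C)C(=O)C=C(C(C)C)C2=O)cc1C | target

Total step count: 15. Longest linear sequence: 11 (steps 1–7, 11, 13, 14, 15).

Steps most likely to fail

Step 6. Three ortho groups crowd the reacting centres, so C–O bond formation at copper may be too slow. Hydrodeiodination of the halide and oxidative decay of the electron-rich phenoxide could then take over.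
- The fallback removes the metal and uses ligand coupling at iodine(III), which ortho substituents hinder much less.
- It sets out from 2 and 3. Iodide 3 is oxidised with mCPBA in the presence of TsOH and arene 2 (CH2Cl2, rt). Arene 2 is attacked para to its methoxy group, which gives the symmetric salt bis(2-isopropyl-4-methoxy-5-methylphenyl)iodonium tosylate F1.
- The potassium salt of 10 (t-BuOK, THF) is then arylated with F1 at rt to 60 °C.
- The fallback rejoins the route at 11, and the iodide released can be recycled.

Step 13. An aryloxide is a far better leaving group than an alkoxide. Several processes may therefore erode the step: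
- attack at the aryloxy-bearing carbon
- expulsion of aryloxide from the lithium alkoxide on warming
- interference by the sulfinate salt of the Shapiro mixture
- hydrolysis of the vinylogous aryl ester during work-up and chromatography

The fallback changes the source of the nucleophile and never liberates the carbinol.
- It sets out from 19. Reagent 22 is generated free of sulfinate from purchased 2-bromo-3-methylbut-1-ene (t-BuLi, 2 equiv, Et2O, −78 °C) and added to 19 at −78 °C.
- The alkoxide is capped in the flask with TMSCl, giving (±)-3-(ArO)-2-methyl-4-(3-methylbut-1-en-2-yl)-4-(trimethylsilyloxy)cyclobut-2-en-1-one F2, a neutral compound that should tolerate chromatography.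
- Heating F2 in degassed toluene runs the same 4π opening (silyloxy also turns outward) and 6π closure. This gives 3-(ArO)-5-isopropyl-2-methyl-4-(trimethylsilyloxy)phenol F3.
- Brief methanolysis (cat. HCl, MeOH) rejoins the route at 26.

Step 11. The chloride may hydrolyse or self-condense through its acidic methyl group before the hindered phenoxide engages, and preparing and handling it adds losses.
- The fallback attaches the phenol first and the methyl group afterwards, which makes steps 8–10 unnecessary.
- It sets out from 12. Phenoxide 18 is added to an excess of purchased 3,4-dichlorocyclobut-3-ene-1,2-dione (THF, −78 °C), a more electrophilic partner without acidic C–H, to give 3-(ArO)-4-chlorocyclobut-3-ene-1,2-dione F4.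
- Stille cross-coupling of this halocyclobutenedione with Me4Sn (Pd2(dba)3, tri(2-furyl)phosphine, CuI, dioxane, 50 °C) installs the methyl group.
- The fallback rejoins the route at 19.

Further compounds
F1 | step 6 | bis(2-isopropyl-4-methoxy-5-methylphenyl)iodonium tosylate | COc1cc(C(C)C)c([I+]c2cc(C)c(OC)cc2C(C)C)cc1C.Cc1ccc(S(=O)(=O)[O-])cc1
F2 | step 13 | (±)-3-(ArO)-2-methyl-4-(3-methylbut-1-en-2-yl)-4-(trimethylsilyloxy)cyclobut-2-en-1-one | COc1cc(C(C)C)c(Oc2c(C)c(OC)cc(C(C)C)c2OC2=C(C)C(=O)C2(O[Si](C)(C)C)C(=C)C(C)C)cc1C
F3 | step 13 | 3-(ArO)-5-isopropyl-2-methyl-4-(trimethylsilyloxy)phenol | COc1cc(C(C)C)c(Oc2c(C)c(OC)cc(C(C)C)c2Oc2c(C)c(O)cc(C(C)C)c2O[Si](C)(C)C)cc1C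
F4 | step 11 | 3-(ArO)-4-chlorocyclobut-3-ene-1,2-dione | COc1cc(C(C)C)c(Oc2c(C)c(OC)cc(C(C)C)c2OC2=C(Cl)C(=O)C2=O)cc1C
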